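**Assumptions.** Gibberellic acid (GA3), a bulk fermentation product sold enantiopure by all major suppliers, counts as a commercial starting material. The route is therefore a relay synthesis from GA3. Numbering and α/β descriptors follow the ent-gibberellane convention. The target is 15β-hydroxy-GA1. Its C15-OH is cis to the C7 acid and H-9, and endo on the C/D bicyclo[3.2.1]octane (facing C11).

## Retrosynthetic overview
1. GA72 ⇐ its C7 allyl ester, cleaved last under neutral Pd(0) conditions. This avoids base (retro-aldol epimerisation at C3) and acid (C/D rearrangement).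
2. 15β-OH ⇐ exo (α-face) 1,2-hydride addition to the 16-en-15-one ⇐ MnO2 oxidation of the 15α-ol ⇐ SeO2 allylic hydroxylation of GA1 allyl ester.
3. Saturated ring A with 3β-OH ⇐ bulky-hydride reduction of the 3-ketone ⇐ CuH 1,4-reduction of the 1-en-3-one ⇐ oxidation of GA3 allyl ester.
4. No ring is constructed. Rings A–D, the 19,10-γ-lactone and the C4, C5, C6, C8, C9, C10 and C13 stereocentres are bought in GA3. C3 is erased and reset, and C15 is new.

## Route

**Step 1**
Reactants: 1 gibberellic acid (GA3); 2 allyl bromide
Product: 3 GA3 allyl ester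
Conditions: allyl bromide (1.5 equiv), KHCO3 (2 equiv), DMF, rt, 12 h
Reagents that add atoms: allyl bromide, C=CCBr
Why: This is a carboxylate SN2 O-alkylation in which bicarbonate ionises only the C7 acid, so the alcohols, the base-sensitive allylic lactone and all stereocentres are untouched.

**Step 2**
Reactants: 3 GA3 allyl ester
Product: 4 3-oxo-GA3 allyl ester (1-en-3-one)
Conditions: DMP (1.3 equiv), NaHCO3, CH2Cl2, 0 °C → rt
Reagents that add atoms: none
Why: In this Dess–Martin oxidation C3-OH is the only oxidisable alcohol (C13-OH is tertiary), and the C3 stereocentre is erased deliberately to activate the Δ1 alkene.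

**Step 3**
Reactants: 4 3-oxo-GA3 allyl ester
Product: 5 3-oxo-GA1 allyl ester (saturated 3-ketone)
Conditions: [(Ph3P)CuH]6 (0.5 equiv), H2O (5 equiv), degassed PhMe, rt
Reagents that add atoms: none (H only)
Why: The Stryker conjugate (1,4-hydride) reduction touches only the electron-poor Δ1 alkene and spares the 16(17)- and allyl alkenes, the enolate has no β-leaving group (the lactone O is γ), and no stereocentre is formed.

**Step 4**
Reactants: 5 3-oxo-GA1 allyl ester
Product: 6 GA1 allyl ester (3β-OH)
Conditions: K-Selectride (2.2 equiv), THF, −78 °C; quench at −78 °C with sat. aq KH2PO4; pH 7 H2O2 work-up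
Reagents that add atoms: none (H only)
Why: In this bulky-borohydride ketone reduction the β face of C3 is blocked by axial H-1β and H-5β, so hydride enters equatorially from the α (lactone) side to give the axial 3β-OH, and the cold phosphate quench prevents retro-aldol epimerisation.

**Step 5**
Reactants: 6 GA1 allyl ester
Product: 7 15α-hydroxy-GA1 allyl ester
Conditions: SeO2 (0.5 equiv), t-BuOOH (5.5 M in decane, 3 equiv), CH2Cl2, 0 °C → rt
Reagents that add atoms: selenium dioxide, O=[Se]=O (O source); re-oxidant tert-butyl hydroperoxide, CC(C)(C)OO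
Why: In this SeO2/TBHP allylic hydroxylation (ene, then [2,3]-shift) C15 carries the only allylic C–H (C13 is quaternary) and oxygen arrives on the open exo/α face, but the configuration and any over-oxidised 8 do not matter because Step 6 converges both.

**Step 6**
Reactants: 7 15α-hydroxy-GA1 allyl ester
Product: 8 15-oxo-GA1 allyl ester (16-en-15-one)
Conditions: activated MnO2 (25 equiv), CH2Cl2, rt; filter through Celite
Reagents that add atoms: none
Why: MnO2 oxidation is selective for allylic alcohols, so it takes the 15-ol and leaves the saturated 3β-OH and tertiary 13-OH, which removes the need for hydroxyl protection.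

**Step 7**
Reactants: 8 15-oxo-GA1 allyl ester
Product: 9 GA72 allyl ester (15β-OH)
Conditions: CeCl3·7H2O (1.5 equiv), NaBH4 (1.2 equiv), MeOH, −78 → −40 °C, 30 min; sat. NH4Cl
Reagents that add atoms: none (H only)
Why: The Luche reduction enforces 1,2-addition, and because the endo/β face of C15 is blocked by the axial endo H-11 and the β-C7 ester, hydride enters from the exo/α (C14) side and sets the 15β-OH; the low temperature and short time avoid lactonisation onto C7.

**Step 8**
Reactants: 9 GA72 allyl ester
Product: 10 gibberellin A72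
Conditions: Pd(PPh3)4 (5 mol %), morpholine (5 equiv), THF, rt, 1 h; cold aq citric acid to pH 3, EtOAc extraction
Reagents that add atoms: none
Why: In this Tsuji–Trost deallylation only the allyl ester ionises to a π-allyl complex, so the free allylic alcohols, the saturated lactone and the 3β-hydroxy-lactone stereocentre are inert under near-neutral conditions.

## Compound list

| No. | Name | SMILES | Role |
|---|---|---|---|
| 1 | Gibberellic acid (GA3) | `C=C1C[C@]23C[C@@]1(O)CC[C@H]2[C@@]12C=C[C@H](O)[C@@](C)(C(=O)O1)[C@H]2[C@@H]3C(=O)O` | starting material |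
| 2 | Allyl bromide | `C=CCBr` | starting material |
| 3 | GA3 allyl ester | `C=C1C[C@]23C[C@@]1(O)CC[C@H]2[C@@]12C=C[C@H](O)[C@@](C)(C(=O)O1)[C@H]2[C@@H]3C(=O)OCC=C` | intermediate |
| 4 | 3-Oxo-GA3 allyl ester (1-en-3-one) | `C=C1C[C@]23C[C@@]1(O)CC[C@H]2[C@@]12C=CC(=O)[C@@](C)(C(=O)O1)[C@H]2[C@@H]3C(=O)OCC=C` | intermediate |
| 5 | 3-Oxo-GA1 allyl ester | `C=C1C[C@]23C[C@@]1(O)CC[C@H]2[C@@]12CCC(=O)[C@@](C)(C(=O)O1)[C@H]2[C@@H]3C(=O)OCC=C` | intermediate |
| 6 | GA1 allyl ester (3β-OH) | `C=C1C[C@]23C[C@@]1(O)CC[C@H]2[C@@]12CC[C@H](O)[C@@](C)(C(=O)O1)[C@H]2[C@@H]3C(=O)OCC=C` | intermediate |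
| 7 | 15α-Hydroxy-GA1 allyl ester | `C=C1[C@H](O)[C@]23C[C@@]1(O)CC[C@H]2[C@@]12CC[C@H](O)[C@@](C)(C(=O)O1)[C@H]2[C@@H]3C(=O)OCC=C` | intermediate |
| 8 | 15-Oxo-GA1 allyl ester | `C=C1C(=O)[C@]23C[C@@]1(O)CC[C@H]2[C@@]12CC[C@H](O)[C@@](C)(C(=O)O1)[C@H]2[C@@H]3C(=O)OCC=C` | intermediate |
| 9 | GA72 allyl ester (15β-OH) | `C=C1[C@@H](O)[C@]23C[C@@]1(O)CC[C@H]2[C@@]12CC[C@H](O)[C@@](C)(C(=O)O1)[C@H]2[C@@H]3C(=O)OCC=C` | intermediate |
| 10 | Gibberellin A72 | `C=C1[C@@H](O)[C@]23C[C@@]1(O)CC[C@H]2[C@@]12CC[C@H](O)[C@@](C)(C(=O)O1)[C@H]2[C@@H]3C(=O)O` | target |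

## Summary
Total steps: 8. Longest linear sequence: 8 (fully linear from GA3).

**Steps most likely to fail**
1. **Step 7 (Luche reduction).** The risks are competing 1,4-reduction of the exocyclic enone and attack of the new 15β-alkoxide on the C7 ester.
   - Fallback: mask the enone. Treat 8 with (PhSe)2/NaBH4 in EtOH, which adds PhSe⁻ to C17 and reduces the now-saturated ketone from the same exo face.
   - Then oxidise with H2O2. Selenoxide syn-elimination (the only β-H is on C16) regenerates the 16(17)-methylene.
2. **Step 5 (SeO2 hydroxylation).** The risks are low conversion, formation of the 15-en-17-al, and 13-OH-assisted C/D Wagner–Meerwein rearrangement.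
   - Fallback: install the C15 oxygen through the nor-ketone, using a non-olefinic ester (for example TMSE) and 3,13-O-silyl protection.
   - Sequence: Lemieux–Johnson cleavage to the 17-nor-16-ketone, Rubottom oxidation at C15 (the only enolisable site), then Wittig methylenation. The route rejoins at Step 6.
3. **Step 6 (MnO2 oxidation).** The risk is a sluggish reaction, because the carbinol C–H of the 15α-ol is endo and hindered, with the free 3β-OH also present.
   - Fallback: give up chemoselective oxidation. Silylate the 3-OH (TESCl/imidazole, selective over the tertiary 13-OH) straight after Step 4.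
   - After SeO2, use a non-selective oxidant (DMP). Run the Luche reduction, then remove TES with HF·pyridine before deallylation (two extra steps).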